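**Retrosynthetic overview**
1. Target 19 ⇐ bis-N-tosyl 4-iodooxazole 18 (global detosylation) ⇐ C4–H oxazole 17 (late electrophilic iodination at the only free oxazole position).
2. Oxazole ⇐ α-acylamino ketone 14 (Robinson–Gabriel cyclodehydration); amide C–N bond from aminoketone 12 and 2-(trichloroacetyl)pyrrole 13.
3. Aminoketone 12 ⇐ β-keto ester 9 ⇐ key C–C bond (indole-CO–CH(N)): crossed Claisen condensation of the glycinate ester enolate from 7 with indole-3-carbonyl chloride 6.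
4. 6 ⇐ 6-bromo-4-methoxyindole 1 by Vilsmeier formylation, N-tosylation, Pinnick oxidation and chlorination.
5. Ring order: the indole and pyrrole rings are bought intact; the oxazole is the only ring built (step 8).

Assumption: the target has no stereocentre, so no stereocontrol is needed; 6-bromo-4-methoxy-1H-indole is taken as a catalogue building block. "Tosyl" = 4-methylbenzenesulfonyl.

**Route**

Step 1
Reactants: 1 6-bromo-4-methoxy-1H-indole
Product: 3 6-bromo-4-methoxy-1H-indole-3-carbaldehyde, via iminium chloride 2 (not isolated)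
Conditions: POCl3 (1.2 equiv), DMF, 0 °C to 40 °C; then 2 M NaOH (aq), 0 °C to 80 °C
Reagents that add atoms: N,N-dimethylformamide CN(C)C=O (formyl carbon); water O (carbonyl oxygen, on hydrolysis)
Why: Vilsmeier–Haack formylation; the chloroiminium ion attacks the most nucleophilic indole carbon C3 (further activated by 4-OMe) and basic hydrolysis of the iminium gives the aldehyde.

Step 2
Reactants: 3 6-bromo-4-methoxy-1H-indole-3-carbaldehyde
Product: 4 6-bromo-4-methoxy-1-tosyl-1H-indole-3-carbaldehyde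
Conditions: TsCl (1.2 equiv), Et3N (2 equiv), DMAP (0.1 equiv), CH2Cl2, 0 °C to rt
Reagents that add atoms: 4-methylbenzenesulfonyl chloride Cc1ccc(cc1)S(=O)(=O)Cl
Why: DMAP-catalysed N-sulfonylation of the N–H acidified by the 3-formyl group; the tosyl group removes the acidic N–H and deactivates the indole for the following steps.

Step 3
Reactants: 4 6-bromo-4-methoxy-1-tosyl-1H-indole-3-carbaldehyde
Product: 5 6-bromo-4-methoxy-1-tosyl-1H-indole-3-carboxylic acid
Conditions: NaClO2 (3 equiv), NaH2PO4 (3 equiv), 2-methyl-2-butene (10 equiv), t-BuOH/THF/H2O, 0 °C to rt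
Reagents that add atoms: sodium chlorite [Na+].[O-]Cl=O
Why: Pinnick oxidation; chlorous acid oxidises only the aldehyde, the alkene scavenges HOCl, and the N-tosyl indole is not chlorinated.

Step 4
Reactants: 5 6-bromo-4-methoxy-1-tosyl-1H-indole-3-carboxylic acid
Product: 6 6-bromo-4-methoxy-1-tosyl-1H-indole-3-carbonyl chloride
Conditions: (COCl)2 (1.5 equiv), DMF (cat.), CH2Cl2, 0 °C to rt; evaporate, azeotrope with toluene, use crude
Reagents that add atoms: oxalyl chloride ClC(=O)C(Cl)=O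
Why: Acid chloride formation under Vilsmeier-type catalysis; a non-enolisable aroyl chloride is a clean acyl donor for the next step.

Step 5 (key step)
Reactants: 6 6-bromo-4-methoxy-1-tosyl-1H-indole-3-carbonyl chloride; 7 tert-butyl N-(diphenylmethylidene)glycinate
Product: 9 tert-butyl 3-(6-bromo-4-methoxy-1-tosyl-1H-indol-3-yl)-2-[(diphenylmethylidene)amino]-3-oxopropanoate (racemic), via lithium enolate 8 (not isolated)
Conditions: 7 (2.1 equiv), LiN(SiMe3)2 (2.1 equiv), THF, −78 °C, 30 min; then 6 in THF added slowly, −78 °C to −40 °C; AcOH/NH4Cl (aq) quench; use crude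
Reagents that add atoms: none
Why: Crossed Claisen condensation, with chloride as the leaving group: the stabilised glycinate ester enolate is C-acylated to a β-keto ester, and the second equivalent of enolate deprotonates the more acidic product so it is not acylated twice. The new C2 centre is racemic and labile and is removed in step 6.

Step 6
Reactants: 9 tert-butyl 3-(6-bromo-4-methoxy-1-tosyl-1H-indol-3-yl)-2-[(diphenylmethylidene)amino]-3-oxopropanoate
Product: 12 2-amino-1-(6-bromo-4-methoxy-1-tosyl-1H-indol-3-yl)ethan-1-one hydrochloride, via amino keto ester hydrochloride 10 (not isolated), via amino keto acid hydrochloride 11 (not isolated)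
Conditions: 2 M HCl (aq), THF, rt; evaporate, triturate with Et2O; then 4 M HCl in dioxane, 50 °C
Reagents that add atoms: hydrogen chloride Cl
Why: Imine hydrolysis, acidolysis of the tert-butyl ester and decarboxylation of the β-keto acid; the amine stays protonated, so the α-aminoketone cannot self-condense, and the N-tosyl and aryl ether groups are acid-stable.

Step 7
Reactants: 12 2-amino-1-(6-bromo-4-methoxy-1-tosyl-1H-indol-3-yl)ethan-1-one hydrochloride; 13 2,2,2-trichloro-1-(1H-pyrrol-2-yl)ethan-1-one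
Product: 14 N-[2-(6-bromo-4-methoxy-1-tosyl-1H-indol-3-yl)-2-oxoethyl]-1H-pyrrole-2-carboxamide
Conditions: 13 (1.1 equiv), Et3N (2.2 equiv, added slowly), MeCN, 0 °C to rt
Reagents that add atoms: none
Why: Haloform-type acyl transfer (aminolysis of a trichloromethyl ketone with loss of CHCl3); the pyrrole N–H needs no protection, and slow release of the free amine in the presence of the acyl donor suppresses dihydropyrazine formation.

Step 8
Reactants: 14 N-[2-(6-bromo-4-methoxy-1-tosyl-1H-indol-3-yl)-2-oxoethyl]-1H-pyrrole-2-carboxamide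
Product: 15 5-(6-bromo-4-methoxy-1-tosyl-1H-indol-3-yl)-2-(1H-pyrrol-2-yl)-1,3-oxazole
Conditions: PPh3 (2 equiv), C2Cl6 (2 equiv), Et3N (4 equiv), CH2Cl2, 0 °C to rt
Reagents that add atoms: none
Why: Robinson–Gabriel cyclodehydration under mild phosphonium activation; O-attack on the activated carbonyl and loss of water give the aromatic 2,5-disubstituted oxazole without strong acid.

Step 9
Reactants: 15 5-(6-bromo-4-methoxy-1-tosyl-1H-indol-3-yl)-2-(1H-pyrrol-2-yl)-1,3-oxazole
Product: 17 5-(6-bromo-4-methoxy-1-tosyl-1H-indol-3-yl)-2-(1-tosyl-1H-pyrrol-2-yl)-1,3-oxazole, via sodium pyrrolide 16 (not isolated)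
Conditions: NaH (1.3 equiv), THF/DMF, 0 °C; then TsCl (1.3 equiv), 0 °C to rt
Reagents that add atoms: 4-methylbenzenesulfonyl chloride Cc1ccc(cc1)S(=O)(=O)Cl
Why: N-sulfonylation of the only remaining N–H; the sulfonyl group strongly deactivates the pyrrole so it does not compete in the iodination.

Step 10
Reactants: 17 5-(6-bromo-4-methoxy-1-tosyl-1H-indol-3-yl)-2-(1-tosyl-1H-pyrrol-2-yl)-1,3-oxazole
Product: 18 5-(6-bromo-4-methoxy-1-tosyl-1H-indol-3-yl)-4-iodo-2-(1-tosyl-1H-pyrrol-2-yl)-1,3-oxazole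
Conditions: NIS (1.15 equiv), TFA (0.3 equiv), MeCN, 0 °C to rt (40 °C if slow), dark
Reagents that add atoms: N-iodosuccinimide O=C1CCC(=O)N1I
Why: Electrophilic aromatic iodination; oxazole C4 is the enol-ether-like β-carbon of the O1–C5=C4 unit and the only free oxazole position, both azole rings are deactivated by N-sulfonyl groups, and the benzo positions C5 and C7 are each flanked by two substituents.

Step 11
Reactants: 18 5-(6-bromo-4-methoxy-1-tosyl-1H-indol-3-yl)-4-iodo-2-(1-tosyl-1H-pyrrol-2-yl)-1,3-oxazole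
Product: 19 6-bromo-3-[4-iodo-2-(1H-pyrrol-2-yl)-1,3-oxazol-5-yl]-4-methoxy-1H-indole
Conditions: 2 M NaOH (aq, 6 equiv), MeOH/THF 1:1, 60 °C; NH4Cl (aq) work-up
Reagents that add atoms: none
Why: Nucleophilic N-desulfonylation of both azole sulfonamides by hydroxide/methoxide at sulfur; the aryl bromide, the 4-iodooxazole and the methyl ether are inert to these non-reducing conditions.

**Compound list**
1 | 6-bromo-4-methoxy-1H-indole | COc1cc(Br)cc2[nH]ccc12 | starting material
2 | [(6-bromo-4-methoxy-1H-indol-3-yl)methylidene]dimethylammonium chloride (not isolated) | COc1cc(Br)cc2[nH]cc(C=[N+](C)C)c12.[Cl-] | intermediate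
3 | 6-bromo-4-methoxy-1H-indole-3-carbaldehyde | COc1cc(Br)cc2[nH]cc(C=O)c12 | intermediate
4 | 6-bromo-4-methoxy-1-tosyl-1H-indole-3-carbaldehyde | COc1cc(Br)cc2n(S(=O)(=O)c3ccc(C)cc3)cc(C=O)c12 | intermediate
5 | 6-bromo-4-methoxy-1-tosyl-1H-indole-3-carboxylic acid | COc1cc(Br)cc2n(S(=O)(=O)c3ccc(C)cc3)cc(C(=O)O)c12 | intermediate
6 | 6-bromo-4-methoxy-1-tosyl-1H-indole-3-carbonyl chloride | COc1cc(Br)cc2n(S(=O)(=O)c3ccc(C)cc3)cc(C(=O)Cl)c12 | intermediate
7 | tert-butyl N-(diphenylmethylidene)glycinate | CC(C)(C)OC(=O)CN=C(c1ccccc1)c1ccccc1 | starting material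
8 | lithium enolate of 7 (not isolated) | [Li+].CC(C)(C)OC([O-])=CN=C(c1ccccc1)c1ccccc1 | intermediate
9 | tert-butyl 3-(6-bromo-4-methoxy-1-tosyl-1H-indol-3-yl)-2-[(diphenylmethylidene)amino]-3-oxopropanoate (racemic, labile C2) | COc1cc(Br)cc2n(S(=O)(=O)c3ccc(C)cc3)cc(C(=O)C(N=C(c3ccccc3)c3ccccc3)C(=O)OC(C)(C)C)c12 | intermediate
10 | tert-butyl 2-amino-3-(6-bromo-4-methoxy-1-tosyl-1H-indol-3-yl)-3-oxopropanoate hydrochloride (racemic; not isolated) | COc1cc(Br)cc2n(S(=O)(=O)c3ccc(C)cc3)cc(C(=O)C(N)C(=O)OC(C)(C)C)c12.Cl | intermediate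
11 | 2-amino-3-(6-bromo-4-methoxy-1-tosyl-1H-indol-3-yl)-3-oxopropanoic acid hydrochloride (racemic; not isolated) | COc1cc(Br)cc2n(S(=O)(=O)c3ccc(C)cc3)cc(C(=O)C(N)C(=O)O)c12.Cl | intermediate
12 | 2-amino-1-(6-bromo-4-methoxy-1-tosyl-1H-indol-3-yl)ethan-1-one hydrochloride | COc1cc(Br)cc2n(S(=O)(=O)c3ccc(C)cc3)cc(C(=O)CN)c12.Cl | intermediate
13 | 2,2,2-trichloro-1-(1H-pyrrol-2-yl)ethan-1-one | O=C(c1ccc[nH]1)C(Cl)(Cl)Cl | starting material
14 | N-[2-(6-bromo-4-methoxy-1-tosyl-1H-indol-3-yl)-2-oxoethyl]-1H-pyrrole-2-carboxamide | COc1cc(Br)cc2n(S(=O)(=O)c3ccc(C)cc3)cc(C(=O)CNC(=O)c3ccc[nH]3)c12 | intermediate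
15 | 5-(6-bromo-4-methoxy-1-tosyl-1H-indol-3-yl)-2-(1H-pyrrol-2-yl)-1,3-oxazole | COc1cc(Br)cc2n(S(=O)(=O)c3ccc(C)cc3)cc(-c3cnc(-c4ccc[nH]4)o3)c12 | intermediate
16 | sodium pyrrolide of 15 (not isolated) | COc1cc(Br)cc2n(S(=O)(=O)c3ccc(C)cc3)cc(-c3cnc(-c4ccc[n-]4)o3)c12.[Na+] | intermediate
17 | 5-(6-bromo-4-methoxy-1-tosyl-1H-indol-3-yl)-2-(1-tosyl-1H-pyrrol-2-yl)-1,3-oxazole | COc1cc(Br)cc2n(S(=O)(=O)c3ccc(C)cc3)cc(-c3cnc(-c4cccn4S(=O)(=O)c4ccc(C)cc4)o3)c12 | intermediate
18 | 5-(6-bromo-4-methoxy-1-tosyl-1H-indol-3-yl)-4-iodo-2-(1-tosyl-1H-pyrrol-2-yl)-1,3-oxazole | COc1cc(Br)cc2n(S(=O)(=O)c3ccc(C)cc3)cc(-c3oc(-c4cccn4S(=O)(=O)c4ccc(C)cc4)nc3I)c12 | intermediate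
19 | 6-bromo-3-[4-iodo-2-(1H-pyrrol-2-yl)-1,3-oxazol-5-yl]-4-methoxy-1H-indole | COc1cc(Br)cc2[nH]cc(-c3oc(-c4ccc[nH]4)nc3I)c12 | target

**Totals**
Total step count: 11. Longest linear sequence: 11 steps (1 to 19); 7 and 13 enter as purchased fragments.

**Three steps most likely to fail, each with a fallback**

Step 5, the Claisen C-acylation. The risks are O-acylation, attack of the enolate on the sulfonyl group, and poor conversion of the acyl chloride next to the peri-methoxy group. The fallback sets out from aldehyde 4 and builds the same C–C bond by a nitroaldol (Henry) addition. Nitromethane with catalytic DBU in THF at 0 °C gives racemic 1-(6-bromo-4-methoxy-1-tosyl-1H-indol-3-yl)-2-nitroethan-1-ol F1. Zn dust in aqueous HCl/EtOH reduces the nitro group without touching C–Br and gives racemic 2-amino-1-(6-bromo-4-methoxy-1-tosyl-1H-indol-3-yl)ethan-1-ol F2. Acylation with 13 and Et3N in MeCN gives racemic N-[2-(6-bromo-4-methoxy-1-tosyl-1H-indol-3-yl)-2-hydroxyethyl]-1H-pyrrole-2-carboxamide F3. Dess–Martin periodinane in NaHCO3-buffered CH2Cl2 oxidises the secondary alcohol, and the route is rejoined at keto amide 14.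

Step 7, acylation of the free α-aminoketone. The risk is self-condensation to a dihydropyrazine once the salt is neutralised. The fallback sets out from 9 and acylates before decarboxylation. Mild hydrolysis (1 M HCl, THF, rt) leaves the tert-butyl ester intact, and the hydrochloride 10 is isolated. Acylation with 13 and Et3N gives tert-butyl 3-(6-bromo-4-methoxy-1-tosyl-1H-indol-3-yl)-3-oxo-2-[(1H-pyrrole-2-carbonyl)amino]propanoate F4. TFA in CH2Cl2 followed by gentle warming cleaves the ester and decarboxylates through the transient 3-(6-bromo-4-methoxy-1-tosyl-1H-indol-3-yl)-3-oxo-2-[(1H-pyrrole-2-carbonyl)amino]propanoic acid F5. The route is rejoined at keto amide 14.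

Step 10, the C4 iodination. The risk is competing iodination of the methoxy-activated benzo ring (C7) or of the pyrrole. The fallback sets out from 12 and places the iodine by anionic chemistry before the pyrrole is attached. Formylation with acetic formic anhydride and Et3N in CH2Cl2 gives N-[2-(6-bromo-4-methoxy-1-tosyl-1H-indol-3-yl)-2-oxoethyl]formamide F6. Cyclodehydration with PPh3/C2Cl6/Et3N gives 5-(6-bromo-4-methoxy-1-tosyl-1H-indol-3-yl)-1,3-oxazole F7. Deprotonation at oxazole C2 with excess LiN(SiMe3)2 in THF/DMPU at −78 °C and quenching with I2 iodinates C4 (through the ring-opened isocyano enolate) and C2, giving 5-(6-bromo-4-methoxy-1-tosyl-1H-indol-3-yl)-2,4-diiodo-1,3-oxazole F8. A Suzuki coupling selective for the more electrophilic C2–I, using 1-(tert-butoxycarbonyl)pyrrole-2-boronic acid, Pd(PPh3)4 (zerovalent palladium) and Na2CO3 in dioxane/H2O at 80 °C, gives tert-butyl 2-[5-(6-bromo-4-methoxy-1-tosyl-1H-indol-3-yl)-4-iodo-1,3-oxazol-2-yl]-1H-pyrrole-1-carboxylate F9. NaOH in MeOH/THF at 60 °C removes both the Boc and the tosyl group, and the route is rejoined at target 19.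

**Further compounds**
F1 | step 5 | 1-(6-bromo-4-methoxy-1-tosyl-1H-indol-3-yl)-2-nitroethan-1-ol (racemic) | COc1cc(Br)cc2n(S(=O)(=O)c3ccc(C)cc3)cc(C(O)C[N+](=O)[O-])c12
F2 | step 5 | 2-amino-1-(6-bromo-4-methoxy-1-tosyl-1H-indol-3-yl)ethan-1-ol (racemic) | COc1cc(Br)cc2n(S(=O)(=O)c3ccc(C)cc3)cc(C(O)CN)c12
F3 | step 5 | N-[2-(6-bromo-4-methoxy-1-tosyl-1H-indol-3-yl)-2-hydroxyethyl]-1H-pyrrole-2-carboxamide (racemic) | COc1cc(Br)cc2n(S(=O)(=O)c3ccc(C)cc3)cc(C(O)CNC(=O)c3ccc[nH]3)c12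
F4 | step 7 | tert-butyl 3-(6-bromo-4-methoxy-1-tosyl-1H-indol-3-yl)-3-oxo-2-[(1H-pyrrole-2-carbonyl)amino]propanoate (racemic) | COc1cc(Br)cc2n(S(=O)(=O)c3ccc(C)cc3)cc(C(=O)C(NC(=O)c3ccc[nH]3)C(=O)OC(C)(C)C)c12
F5 | step 7 | 3-(6-bromo-4-methoxy-1-tosyl-1H-indol-3-yl)-3-oxo-2-[(1H-pyrrole-2-carbonyl)amino]propanoic acid (racemic, transient) | COc1cc(Br)cc2n(S(=O)(=O)c3ccc(C)cc3)cc(C(=O)C(NC(=O)c3ccc[nH]3)C(=O)O)c12
F6 | step 10 | N-[2-(6-bromo-4-methoxy-1-tosyl-1H-indol-3-yl)-2-oxoethyl]formamide | COc1cc(Br)cc2n(S(=O)(=O)c3ccc(C)cc3)cc(C(=O)CNC=O)c12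
F7 | step 10 | 5-(6-bromo-4-methoxy-1-tosyl-1H-indol-3-yl)-1,3-oxazole | COc1cc(Br)cc2n(S(=O)(=O)c3ccc(C)cc3)cc(-c3cnco3)c12
F8 | step 10 | 5-(6-bromo-4-methoxy-1-tosyl-1H-indol-3-yl)-2,4-diiodo-1,3-oxazole | COc1cc(Br)cc2n(S(=O)(=O)c3ccc(C)cc3)cc(-c3oc(I)nc3I)c12
F9 | step 10 | tert-butyl 2-[5-(6-bromo-4-methoxy-1-tosyl-1H-indol-3-yl)-4-iodo-1,3-oxazol-2-yl]-1H-pyrrole-1-carboxylate | COc1cc(Br)cc2n(S(=O)(=O)c3ccc(C)cc3)cc(-c3oc(-c4cccn4C(=O)OC(C)(C)C)nc3I)c12
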